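- The constants of these steps stand hidden, but one time can be read from the runs: the lifetime of Q, in which Q falls by a factor e. It shows in how fast E closes on its last reading, on the assumption that E stops when Q stops.

| flask | X | Q | J | remark | time |
|---|---|---|---|---|---|
| south-east | 0.50 M | 1 M | 0.50 M | run made earlier |  |
| south-west | 0.50 M | 0.50 M | 0.50 M | run made earlier |  |
| north-east | 0.50 M | 0.75 M | 0.50 M | run made earlier |  |
| midnight | 0.50 M | 1.00 M | 0.500 M | everything together at the start | 2.5 h |
| noon | 0.50 M (in portions, 5, over 1.5 h) | 1.00 M | 0.500 M | first portion at the start, last at 1.5 h | 2.5 h |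
| summer | 0.50 M | 1.00 M | 0.500 M (fed, over 1.5 h) | all else is in the flask from the start; the feed brings no volume worth counting | 2.5 h |
| dusk | 0.50 M (fed, over 1.5 h) | 1.00 M | 0.500 M | all else is in the flask from the start; the feed brings no volume worth counting | 2.5 h |

south-east run (percent of the X charged)

| time / min | D / % | E / % |
|---|---|---|
| 12.0 | 8.8 | 18.5 |
| 30.0 | 11.2 | 25.3 |
| 60.0 | 11.6 | 29.2 |
| 90.0 | 12.2 | 30.0 |

south-west run (percent of the X charged)

| time / h | D / % | E / % |
|---|---|---|
| 0.417 | 20.7 | 10.5 |
| 1.00 | 27.7 | 11.6 |
| 2.00 | 34.0 | 11.7 |
| 3.00 | 36.2 | 11.7 |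

north-east run (percent of the X charged)

| time / h | D / % | E / % |
|---|---|---|
| 0.250 | 12.5 | 15.2 |
| 0.500 | 14.9 | 18.1 |
| 1.33 | 19.1 | 19.5 |
| 3.00 | 21.0 | 20.6 |

(scatter of a reading: 0.3 percentage points)

- steps thought possible: X <-> Z; Q -> L; X + J -> D; J + Q -> G; X + Q -> E

* the flask that comes out highest in amount of D, in percent of the X charged, or "all alike" when all lie within 1.5 percentage points (midnight / noon / summer / dusk / all alike)
* D at the end, in percent of the X charged, midnight
* D at the end, in percent of the X charged, noon
* D at the end, in percent of the X charged, summer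
* D at the end, in percent of the X charged, dusk

- In the south-east run, the gap to the last E reading shrinks between 12.0 min and 30.0 min at a pace that gives a lifetime of 0.335 h. The north-east run, with another Q charge, gives 0.325 h between 0.250 h and 0.500 h, so two different runs agree.
- The south-east window from the start to the first reading parts from them: it gives 0.209 h, shorter than the later window. That window holds the start, with J at its full charge, and the runs suggest that Q and J destroy each other: at the same time, D reads 27.7% after 1.00 h in the south-west run with 0.50 M of Q, but 11.6% after 60.0 min in the south-east run with 1 M. So the first window is taken to count Q spent on J and is set aside, which leaves a read lifetime of 0.330 h.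
- The Q window, one lifetime of Q divided by the feed time, comes to 22.0%: the share of a steady feed that enters within one lifetime of Q.
- This reckoning expects summer highest: the lifetime is shorter than the feed, so in summer 78.0% of J enters after one lifetime of Q. For dusk, it scales the south-east D reading by the window, which gives 2.68%.
- The forecast names summer, with D at 12.7% in midnight, 5.5% in noon, 34% in summer (26% to 41%) and 5% in dusk, which is above this reckoning. Its ground for summer: “J is fed while Q dies by itself”.
- The flasks give summer as the highest, with D at 30.9%, against 12.9% in midnight, 4.32% in noon and 2.99% in dusk.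

    X ⇌ Z (K = 0.360, k = 2.50 × 10⁻⁴ s⁻¹)
    Q → L (k = 5.60 × 10⁻⁴ s⁻¹)
    X + J → D (k = 8.50 × 10⁻⁴ M⁻¹ s⁻¹)
    J + Q → G (k = 0.00460 M⁻¹ s⁻¹)
    X + Q → E (k = 6.20 × 10⁻⁴ M⁻¹ s⁻¹)

- In summer, the 0.175 M of G at the end equals the amount of J fed in 0.525 h, or 1.59 read lifetimes of Q, while 0.610 M of L stands beside it, and Q, the limiting reagent there, ends at 0% with J at 34.1%.
- In dusk, with X fed over the same time, the Q window of 22.0% stands beside a D that ends at 23.2% of the midnight value.

All runs come from a simulation on assumed constants; noise was put on by code.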